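**Plan** (atom numbers are the drimane numbers of the target: C3 carbinol, C4 gem-dimethyl, C5/C10 ring fusion, C6=C7, C8=C12 exocyclic methylene, C9–C11H2–OAr)

1. Retrosynthesis: cut the C11–O aryl ether; open ring A at C1=C2 and remove the two C4 methyls; rejoin C3 to C8 (reverse Grob fragmentation), which turns ring B into a bicyclo[2.2.2]octenone; cut that at C5–C6 and C7–C8 (Diels–Alder of a 2-siloxy diene with an acetylene equivalent); the cyclohexenone behind it comes from a first Diels–Alder.
2. Enabling feature: in ring B the alkene C6=C7 is flanked by C5 and C8, C8 carries the exocyclic C12 and C3 carries oxygen. A temporary C3–C8 bond therefore makes C5 and C8 the termini of a cyclic 2-oxy diene C5=C4–C3(O)=C8, and the same bond is later the one broken in an O–C3–C8–C12–N+ Grob fragmentation that delivers C8=C12 and the C3 carbonyl.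
3. Forward order: the temporary carbocycle C3–C4–C5–C10–C9–C8 is made first, then ring B inside the bicycle (key step), then fragmentation frees ring B with its diene, then ring A is closed by metathesis, then C4 methylation, reduction and aryl ether formation.
4. Stereochemistry: C9/C10 from the E geometry of the enal and a chiral hydrogen-bond catalyst; C5 from face selection in the key cycloaddition (this fixes the trans ring fusion); C3 from hydride reduction to the equatorial alcohol.

Key step: step 6

Remark: the diol catalyst in step 2 is defined as the enantiomer that gives the (1S,6S) adduct 6.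

Step 1
Reactants: 1 2-[(tert-butyldiphenylsilyl)oxy]acetaldehyde; 2 2-(triphenylphosphoranylidene)propanal
Product: 3 (E)-4-[(tert-butyldiphenylsilyl)oxy]-2-methylbut-2-enal
Conditions: toluene, 80 °C
Reagents that add atoms: none
Why: Wittig olefination with a formyl-stabilized ylide should give the E-enal, which places CH3 and CH2OSi cis on the double bond.

Step 2
Reactants: 3 (E)-4-[(tert-butyldiphenylsilyl)oxy]-2-methylbut-2-enal; 4 (E)-3-[(tert-butyldimethylsilyl)oxy]-N,N-dimethylbuta-1,3-dien-1-amine
Product: 6 (1S,6S)-6-{[(tert-butyldiphenylsilyl)oxy]methyl}-1-methyl-4-oxocyclohex-2-ene-1-carbaldehyde, via amino silyl enol ether cycloadduct 5 (not isolated)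
Conditions: 1-naphthyl-TADDOL (20 mol %, whichever enantiomer leads to 6), toluene, −60 °C; then AcCl, CH2Cl2/Et2O, −78 °C
Reagents that add atoms: none
Why: Normal-demand Diels–Alder reaction in which the amino terminus of 4 bonds to the formyl-bearing carbon (so C10 ends γ to the new ketone), suprafacial addition carries the cis relation of CH3 and CH2OSi from the E-enal into C10/C9, the hydrogen-bonding diol should shield one face of the activated enal to set the absolute configuration, and AcCl then removes Me2N and the silyl group to unveil the enone.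

Step 3
Reactants: 6 (1S,6S)-6-{[(tert-butyldiphenylsilyl)oxy]methyl}-1-methyl-4-oxocyclohex-2-ene-1-carbaldehyde
Product: 7 (4S,5S)-5-{[(tert-butyldiphenylsilyl)oxy]methyl}-4-ethenyl-4-methylcyclohex-2-en-1-one
Conditions: Ph3PCH3Br, KN(SiMe3)2, THF, 0 °C; then 6, −78 → 0 °C
Reagents that add atoms: methyltriphenylphosphonium bromide, C[P+](c1ccccc1)(c1ccccc1)c1ccccc1.[Br-]
Why: Wittig methylenation should occur at the aldehyde much faster than at the conjugated ketone at low temperature, and no stereocentre is touched.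

Step 4
Reactants: 7 (4S,5S)-5-{[(tert-butyldiphenylsilyl)oxy]methyl}-4-ethenyl-4-methylcyclohex-2-en-1-one
Product: 8 (4S,5S)-5-{[(tert-butyldiphenylsilyl)oxy]methyl}-6-[(dimethylamino)methyl]-4-ethenyl-4-methylcyclohex-2-en-1-one (epimers at C6 of the ring)
Conditions: LiN(iPr)2, THF, −78 °C; Me2N=CH2 I, −78 °C → rt
Reagents that add atoms: dimethyl(methylidene)ammonium iodide, C=[N+](C)C.[I-]
Why: Kinetic deprotonation at the α′ carbon C8 (C10 is quaternary, so no γ-deprotonation is possible) followed by Mannich alkylation with the iminium salt installs C12 with a latent leaving group, and the new centre at C8 is flattened in step 5.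

Step 5
Reactants: 8 (4S,5S)-5-{[(tert-butyldiphenylsilyl)oxy]methyl}-6-[(dimethylamino)methyl]-4-ethenyl-4-methylcyclohex-2-en-1-one
Product: 9 2-[(tert-butyldimethylsilyl)oxy]-6-{[(tert-butyldiphenylsilyl)oxy]methyl}-1-[(dimethylamino)methyl]-5-ethenyl-5-methylcyclohexa-1,3-diene (5-methyl cis to 6-CH2OSi)
Conditions: LiN(iPr)2, THF, −78 °C; TBSCl, DMPU, −78 → 0 °C
Reagents that add atoms: tert-butyldimethylsilyl chloride, CC(C)(C)[Si](C)(C)Cl
Why: O-Silylation of the cross-conjugated lithium dienolate (silyl enol ether formation) gives the 2-siloxy diene C5=C4–C3(OSi)=C8 because C8 is the only enolizable position, and NMe2 is too poor a leaving group for E1cB loss at −78 °C.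

Step 6
Reactants: 9 2-[(tert-butyldimethylsilyl)oxy]-6-{[(tert-butyldiphenylsilyl)oxy]methyl}-1-[(dimethylamino)methyl]-5-ethenyl-5-methylcyclohexa-1,3-diene; 10 (E)-1,2-bis(phenylsulfonyl)ethene
Product: 11 2-[(tert-butyldimethylsilyl)oxy]-7-{[(tert-butyldiphenylsilyl)oxy]methyl}-1-[(dimethylamino)methyl]-8-ethenyl-8-methyl-5,6-bis(phenylsulfonyl)bicyclo[2.2.2]oct-2-ene (8-ethenyl and 7-H on the side of the C5–C6 bridge; sulfonyl groups trans, either orientation)
Conditions: toluene, 70 °C
Reagents that add atoms: none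
Why: Concerted normal-demand [4+2] cycloaddition (Diels–Alder reaction) of the electron-rich 2-siloxy diene C5=C4–C3(OTBS)=C8 with the doubly activated acetylene equivalent 10 forms C5–C6 and C7–C8 in one suprafacial event. The closest known reaction type is the cycloaddition of 2-siloxycyclohexa-1,3-dienes with 1,2-bis(phenylsulfonyl)ethene to give bicyclo[2.2.2]octenes. Ring B (C5–C6–C7–C8–C9–C10) closes as one six-membered ring of the bicycle by simultaneous bonding at both diene termini, the other ring (C3–C4–C5–C6–C7–C8) being the temporary one. C5 and C8 become bridgeheads whose configuration relative to C9 and C10 is fixed by the diene face attacked: the dienophile should approach anti to the pseudoaxial C10 methyl and the C9 silyloxymethyl group, that is syn to C9–H and the C10 ethenyl group, and this arrangement later becomes the trans ring fusion (C5–H anti to C10–CH3); the two sulfonyl-bearing centres are trans from the E dienophile and are erased in step 7. The step needs π-facial selectivity only, since the symmetric dienophile removes any regiochemical question, and this is secured by the cis pair of methyl and silyloxymethyl groups on one face; the isolated ethenyl group and the tertiary amine are not expected to compete.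

Step 7
Reactants: 11 Diels–Alder bis-sulfone adduct
Product: 13 7-{[(tert-butyldiphenylsilyl)oxy]methyl}-1-[(dimethylamino)methyl]-8-ethenyl-8-methylbicyclo[2.2.2]oct-5-en-2-one (8-ethenyl and 7-H syn to the C5=C6 bridge), via bicyclic silyl dienol ether 12 (not isolated)
Conditions: Na(Hg) (6 %), NaH2PO4, MeOH/THF, −20 °C; then AcOH/H2O/THF, rt
Reagents that add atoms: none
Why: Reductive elimination of the vicinal bis-sulfone by electron transfer (Julia-type desulfonylation) unmasks the cis C6=C7 alkene, and mild acid hydrolysis of the silyl enol ether gives the bridged ketone, whose bridgehead C8 cannot enolize so no stereocentre is at risk.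

Step 8
Reactants: 13 bridged amino ketone
Product: 14 7-{[(tert-butyldiphenylsilyl)oxy]methyl}-1-[(dimethylamino)methyl]-2,8-diethenyl-8-methylbicyclo[2.2.2]oct-5-en-2-ol (2-ethenyl syn to the C5=C6 bridge)
Conditions: CH2=CHMgBr, CeCl3, THF, −78 °C
Reagents that add atoms: vinylmagnesium bromide, C=C[Mg]Br
Why: 1,2-Addition of the organocerium reagent (Grignard addition with CeCl3) should outpace enolization at C4 and occur from the carbonyl face turned to the C6=C7 bridge, away from the C10 methyl and C9 silyloxymethyl groups.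

Step 9
Reactants: 14 bridged tertiary amino alcohol
Product: 16 1-[6-ethenyl-6-methyl-4-methylidene-5-{[(tert-butyldiphenylsilyl)oxy]methyl}cyclohex-2-en-1-yl]but-3-en-2-one (side chain cis to the 6-methyl and 5-CH2OSi groups), via trimethylammonium iodide 15 (not isolated)
Conditions: MeI, MeCN, rt; then NaH, THF/DMF, 0 °C
Reagents that add atoms: none
Why: Grob fragmentation, in which N-methylation turns C12–N into a nucleofuge and the alkoxide then expels the C3–C8 bond antiperiplanar to C12–N, giving the C3 ketone and the exocyclic C8=C12 alkene conjugated with C6=C7 while C5, C9 and C10 are untouched and the quaternary C8 rules out Hofmann elimination.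

Step 10
Reactants: 16 dienyl vinyl ketone
Product: 17 11-[(tert-butyldiphenylsilyl)oxy]-13,14-dinordrima-1,6,8(12)-trien-3-one (trans-fused; 5α-H, 9α-H, 10β-CH3)
Conditions: second-generation Grubbs catalyst (5 mol %), CH2Cl2, 40 °C
Reagents that add atoms: none
Why: Ring-closing metathesis between the C10 ethenyl group and the vinyl ketone closes ring A as a cyclohexenone with loss of ethene, the ring fusion being trans because C5 and C10 are already fixed, and the s-trans 1,3-diene is a poor metathesis partner.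

Step 11
Reactants: 17 dinor trienone
Product: 19 11-[(tert-butyldiphenylsilyl)oxy]drima-1,6,8(12)-trien-3-one, via 4-monomethyl enone 18 (not isolated)
Conditions: LiN(iPr)2, THF, −78 °C, then MeI; repeated once in the same flask, −78 → 0 °C
Reagents that add atoms: iodomethane, CI
Why: Kinetic α′-enolate alkylation, done twice, places both methyl groups on C4, the only enolizable carbon (the γ position C10 is quaternary), and C4 carries no stereochemistry at the end.

Step 12
Reactants: 19 gem-dimethyl trienone
Product: 21 11-[(tert-butyldiphenylsilyl)oxy]drima-6,8(12)-dien-3β-ol, via saturated 3-ketone 20 (not isolated)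
Conditions: LiBH(s-Bu)3 (L-Selectride, 1.05 equiv), THF, −78 °C; then MeOH, NaBH4, 0 °C
Reagents that add atoms: none
Why: Conjugate hydride reduction of the enone (its carbonyl is shielded by the adjacent quaternary C4) followed by NaBH4 reduction of the ketone, in which axial hydride attack from the α face opposite the axial 4β and 10β methyl groups should give the equatorial 3β alcohol.

Step 13
Reactants: 21 silyl ether alcohol
Product: 22 drima-6,8(12)-diene-3β,11-diol
Conditions: Bu4NF, THF, rt
Reagents that add atoms: none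
Why: Fluoride-mediated desilylation cleaves the silyl ether without touching the diene or the secondary alcohol.

Step 14
Reactants: 22 drima-6,8(12)-diene-3β,11-diol; 23 umbelliferone (7-hydroxy-2H-chromen-2-one)
Product: 24 7-{[3β-hydroxydrima-6,8(12)-dien-11-yl]oxy}-2H-chromen-2-one (CNP0259618.2)
Conditions: PPh3, DIAD, THF, 0 °C → rt
Reagents that add atoms: none
Why: Mitsunobu etherification activates only the primary C11 alcohol, the neopentyl-type secondary 3β-OH next to the gem-dimethyl group being inert, and no stereocentre is involved because C11 is CH2.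

**Compound list**

1 | 2-[(tert-butyldiphenylsilyl)oxy]acetaldehyde | O=CCO[Si](c1ccccc1)(c1ccccc1)C(C)(C)C | starting material
2 | 2-(triphenylphosphoranylidene)propanal | CC(C=O)=P(c1ccccc1)(c1ccccc1)c1ccccc1 | starting material
3 | (E)-4-[(tert-butyldiphenylsilyl)oxy]-2-methylbut-2-enal | O=C/C(C)=C/CO[Si](c1ccccc1)(c1ccccc1)C(C)(C)C | intermediate
4 | (E)-3-[(tert-butyldimethylsilyl)oxy]-N,N-dimethylbuta-1,3-dien-1-amine | CN(C)/C=C/C(=C)O[Si](C)(C)C(C)(C)C | starting material
5 | 4-[(tert-butyldimethylsilyl)oxy]-6-{[(tert-butyldiphenylsilyl)oxy]methyl}-2-(dimethylamino)-1-methylcyclohex-3-ene-1-carbaldehyde (1-methyl cis to 6-CH2OSi; amino carbon either epimer) | CN(C)C1C=C(O[Si](C)(C)C(C)(C)C)C[C@H](CO[Si](c2ccccc2)(c2ccccc2)C(C)(C)C)[C@@]1(C)C=O | intermediate (not isolated)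
6 | (1S,6S)-6-{[(tert-butyldiphenylsilyl)oxy]methyl}-1-methyl-4-oxocyclohex-2-ene-1-carbaldehyde | O=C1C=C[C@](C)(C=O)[C@@H](CO[Si](c2ccccc2)(c2ccccc2)C(C)(C)C)C1 | intermediate
7 | (4S,5S)-5-{[(tert-butyldiphenylsilyl)oxy]methyl}-4-ethenyl-4-methylcyclohex-2-en-1-one | O=C1C=C[C@](C)(C=C)[C@@H](CO[Si](c2ccccc2)(c2ccccc2)C(C)(C)C)C1 | intermediate
8 | (4S,5S)-5-{[(tert-butyldiphenylsilyl)oxy]methyl}-6-[(dimethylamino)methyl]-4-ethenyl-4-methylcyclohex-2-en-1-one (epimers at ring C6) | CN(C)CC1C(=O)C=C[C@](C)(C=C)[C@H]1CO[Si](c1ccccc1)(c1ccccc1)C(C)(C)C | intermediate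
9 | 2-[(tert-butyldimethylsilyl)oxy]-6-{[(tert-butyldiphenylsilyl)oxy]methyl}-1-[(dimethylamino)methyl]-5-ethenyl-5-methylcyclohexa-1,3-diene (5-methyl cis to 6-CH2OSi) | CN(C)CC1=C(O[Si](C)(C)C(C)(C)C)C=C[C@](C)(C=C)[C@H]1CO[Si](c1ccccc1)(c1ccccc1)C(C)(C)C | intermediate
10 | (E)-1,2-bis(phenylsulfonyl)ethene | O=S(=O)(/C=C/S(=O)(=O)c1ccccc1)c1ccccc1 | starting material
11 | 2-[(tert-butyldimethylsilyl)oxy]-7-{[(tert-butyldiphenylsilyl)oxy]methyl}-1-[(dimethylamino)methyl]-8-ethenyl-8-methyl-5,6-bis(phenylsulfonyl)bicyclo[2.2.2]oct-2-ene (8-ethenyl and 7-H on the side of the C5–C6 bridge; trans sulfonyl groups, either orientation) | CN(C)C[C@]12C(O[Si](C)(C)C(C)(C)C)=C[C@H](C(S(=O)(=O)c3ccccc3)C1S(=O)(=O)c1ccccc1)[C@](C)(C=C)[C@H]2CO[Si](c1ccccc1)(c1ccccc1)C(C)(C)C | intermediate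
12 | 2-[(tert-butyldimethylsilyl)oxy]-7-{[(tert-butyldiphenylsilyl)oxy]methyl}-1-[(dimethylamino)methyl]-8-ethenyl-8-methylbicyclo[2.2.2]octa-2,5-diene | CN(C)C[C@]12C(O[Si](C)(C)C(C)(C)C)=C[C@H](C=C1)[C@](C)(C=C)[C@H]2CO[Si](c1ccccc1)(c1ccccc1)C(C)(C)C | intermediate (not isolated)
13 | 7-{[(tert-butyldiphenylsilyl)oxy]methyl}-1-[(dimethylamino)methyl]-8-ethenyl-8-methylbicyclo[2.2.2]oct-5-en-2-one (8-ethenyl and 7-H syn to the C5=C6 bridge) | CN(C)C[C@]12C(=O)C[C@H](C=C1)[C@](C)(C=C)[C@H]2CO[Si](c1ccccc1)(c1ccccc1)C(C)(C)C | intermediate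
14 | 7-{[(tert-butyldiphenylsilyl)oxy]methyl}-1-[(dimethylamino)methyl]-2,8-diethenyl-8-methylbicyclo[2.2.2]oct-5-en-2-ol (2-ethenyl syn to the C5=C6 bridge) | CN(C)C[C@]12[C@](O)(C=C)C[C@H](C=C1)[C@](C)(C=C)[C@H]2CO[Si](c1ccccc1)(c1ccccc1)C(C)(C)C | intermediate
15 | N-methyl trimethylammonium iodide of 14 | C[N+](C)(C)C[C@]12[C@](O)(C=C)C[C@H](C=C1)[C@](C)(C=C)[C@H]2CO[Si](c1ccccc1)(c1ccccc1)C(C)(C)C.[I-] | intermediate (not isolated)
16 | 1-[6-ethenyl-6-methyl-4-methylidene-5-{[(tert-butyldiphenylsilyl)oxy]methyl}cyclohex-2-en-1-yl]but-3-en-2-one (side chain cis to 6-methyl and 5-CH2OSi) | C=CC(=O)C[C@@H]1C=CC(=C)[C@H](CO[Si](c2ccccc2)(c2ccccc2)C(C)(C)C)[C@@]1(C)C=C | intermediate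
17 | 11-[(tert-butyldiphenylsilyl)oxy]-13,14-dinordrima-1,6,8(12)-trien-3-one (trans-fused) | O=C1C=C[C@]2(C)[C@@H](CO[Si](c3ccccc3)(c3ccccc3)C(C)(C)C)C(=C)C=C[C@H]2C1 | intermediate
18 | 4-monomethyl analogue of 17 (C4 either epimer) | O=C1C=C[C@]2(C)[C@@H](CO[Si](c3ccccc3)(c3ccccc3)C(C)(C)C)C(=C)C=C[C@H]2C1C | intermediate (not isolated)
19 | 11-[(tert-butyldiphenylsilyl)oxy]drima-1,6,8(12)-trien-3-one | O=C1C=C[C@]2(C)[C@@H](CO[Si](c3ccccc3)(c3ccccc3)C(C)(C)C)C(=C)C=C[C@H]2C1(C)C | intermediate
20 | 11-[(tert-butyldiphenylsilyl)oxy]drima-6,8(12)-dien-3-one | O=C1CC[C@]2(C)[C@@H](CO[Si](c3ccccc3)(c3ccccc3)C(C)(C)C)C(=C)C=C[C@H]2C1(C)C | intermediate (not isolated)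
21 | 11-[(tert-butyldiphenylsilyl)oxy]drima-6,8(12)-dien-3β-ol | O[C@H]1CC[C@]2(C)[C@@H](CO[Si](c3ccccc3)(c3ccccc3)C(C)(C)C)C(=C)C=C[C@H]2C1(C)C | intermediate
22 | drima-6,8(12)-diene-3β,11-diol | O[C@H]1CC[C@]2(C)[C@@H](CO)C(=C)C=C[C@H]2C1(C)C | intermediate
23 | umbelliferone (7-hydroxy-2H-chromen-2-one) | O=c1ccc2ccc(O)cc2o1 | starting material
24 | 7-{[3β-hydroxydrima-6,8(12)-dien-11-yl]oxy}-2H-chromen-2-one (CNP0259618.2) | C=C1C=C[C@H]2C(C)(C)[C@@H](O)CC[C@]2(C)[C@H]1COc1ccc2ccc(=O)oc2c1 | target

Total step count: 14. Longest linear sequence: 14 steps (1 → 24).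

**Steps most likely to fail**

Step 6. The dienophile may attack the wrong diene face, react too slowly at the fully substituted diene terminus C8, or be consumed by the tertiary amine. The fallback sets out from 8: its lithium cross-conjugated dienolate (LiN(iPr)2, THF, −78 °C) would be added to phenyl vinyl sulfoxide in an anionic double Michael addition. Here the first bond is made at C8, directly next to the C9 stereocentre that shields one face, and the α-sulfinyl carbanion then closes onto C5, giving the bridged keto sulfoxide F1. Thermal syn-elimination of the sulfoxide (toluene, 110 °C, CaCO3) can only occur toward C7 and would return to the route at 13.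

Step 2. The β-substituted enal may add too slowly under hydrogen-bond catalysis, with poor enantiofacial control or with competing hetero-Diels–Alder addition at the aldehyde. The fallback sets out from 3: a Diels–Alder reaction with 2-[(triisopropylsilyl)oxy]buta-1,3-diene, catalysed by a chiral oxazaborolidinium triflimide (from (R)-α,α-diphenylprolinol and o-tolylboronic acid, activated with HNTf2; CH2Cl2, −78 °C), would give the silyl enol ether aldehyde F2. Saegusa–Ito oxidation (Pd(OAc)2, MeCN, rt) would then introduce the C4=C5 double bond and return to the route at 6.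

Step 9. An anionic oxy-Cope shift of the 1,5-diene alkoxide (C3 ethenyl with C6=C7) may compete with fragmentation. The fallback sets out from 13 and reverses the order, so that no such alkoxide ever forms. NaBH4 reduction would give the secondary amino alcohol F3 (either carbinol epimer). N-Methylation with MeI would give the ammonium iodide F4, and NaH would trigger the Grob fragmentation to the aldehyde F5. Addition of CH2=CHMgBr would give the allylic alcohol F6 (both epimers), and Dess–Martin oxidation would return to the route at 16.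

**Further compounds**

F1 | step 6 | 7-{[(tert-butyldiphenylsilyl)oxy]methyl}-1-[(dimethylamino)methyl]-8-ethenyl-8-methyl-5-(phenylsulfinyl)bicyclo[2.2.2]octan-2-one (sulfinyl carbon and sulfur unassigned) | CN(C)C[C@]12C(=O)C[C@H](C(S(=O)c3ccccc3)C1)[C@](C)(C=C)[C@H]2CO[Si](c1ccccc1)(c1ccccc1)C(C)(C)C
F2 | step 2 | (1S,6S)-6-{[(tert-butyldiphenylsilyl)oxy]methyl}-1-methyl-4-[(triisopropylsilyl)oxy]cyclohex-3-ene-1-carbaldehyde | CC(C)[Si](OC1=CC[C@](C)(C=O)[C@@H](CO[Si](c2ccccc2)(c2ccccc2)C(C)(C)C)C1)(C(C)C)C(C)C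
F3 | step 9 | 7-{[(tert-butyldiphenylsilyl)oxy]methyl}-1-[(dimethylamino)methyl]-8-ethenyl-8-methylbicyclo[2.2.2]oct-5-en-2-ol (carbinol either epimer) | CN(C)C[C@]12C(O)C[C@H](C=C1)[C@](C)(C=C)[C@H]2CO[Si](c1ccccc1)(c1ccccc1)C(C)(C)C
F4 | step 9 | N-methyl trimethylammonium iodide of F3 | C[N+](C)(C)C[C@]12C(O)C[C@H](C=C1)[C@](C)(C=C)[C@H]2CO[Si](c1ccccc1)(c1ccccc1)C(C)(C)C.[I-]
F5 | step 9 | 2-[6-ethenyl-6-methyl-4-methylidene-5-{[(tert-butyldiphenylsilyl)oxy]methyl}cyclohex-2-en-1-yl]acetaldehyde | O=CC[C@@H]1C=CC(=C)[C@H](CO[Si](c2ccccc2)(c2ccccc2)C(C)(C)C)[C@@]1(C)C=C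
F6 | step 9 | 1-[6-ethenyl-6-methyl-4-methylidene-5-{[(tert-butyldiphenylsilyl)oxy]methyl}cyclohex-2-en-1-yl]but-3-en-2-ol (carbinol epimers) | C=CC(O)C[C@@H]1C=CC(=C)[C@H](CO[Si](c2ccccc2)(c2ccccc2)C(C)(C)C)[C@@]1(C)C=C
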